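The amounts are tight: 3.00 equiv of reagent stands against 2.00 equiv of second substrate and one of starting material, so the reagent just covers both.

| setting | alpha | delta | beta |
|---|---|---|---|
| starting material | 10 mM | 10 mM | 10 mM |
| second substrate | 2.00 equiv | 2.00 equiv | 2.00 equiv |
| reagent | 3.00 equiv | 3.00 equiv | 3.00 equiv |
| free catalyst | 18 mol% | 18 mol% | 18 mol% |
| temperature | 110 °C | 70 °C | 90 °C |
| time | 40 h | 40 h | 40 h |

    starting material + free catalyst ⇌ catalyst intermediate A (K1 = 50 M⁻¹, k1 = 0.0082 M⁻¹ s⁻¹, Ea1 = 83.0 kJ mol⁻¹, ΔH1 = −79.0 kJ mol⁻¹)
    reagent + catalyst intermediate A → free catalyst + target (k2 = 0.012 M⁻¹ s⁻¹, Ea2 = 63.0 kJ mol⁻¹)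
    second substrate + free catalyst ⇌ catalyst intermediate B (K3 = 22 M⁻¹, k3 = 0.019 M⁻¹ s⁻¹, Ea3 = 74.0 kJ mol⁻¹, ΔH3 = 50.0 kJ mol⁻¹)
    reagent + catalyst intermediate B → free catalyst + second product (k4 = 0.045 M⁻¹ s⁻¹, Ea4 = 65.0 kJ mol⁻¹)
    starting material + reagent → uncatalysed product (k5 = 7.0 × 10⁻⁶ M⁻¹ s⁻¹, Ea5 = 88.0 kJ mol⁻¹)
    catalyst intermediate B → spent catalyst A (k6 = 5.4 × 10⁻⁶ s⁻¹, Ea6 = 120 kJ mol⁻¹)
    reagent + catalyst intermediate A → spent catalyst B (k7 = 1.2 × 10⁻⁴ M⁻¹ s⁻¹, Ea7 = 92.0 kJ mol⁻¹)
    (constants at 70 °C)

- the best flask by amount of target, in percent of the starting material charged; "all alike" if 1.5 percentage points covers them all (alpha / delta / beta / all alike)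
- amount of target at the end, in percent of the starting material charged, alpha
- amount of target at the end, in percent of the starting material charged, delta
- amount of target at the end, in percent of the starting material charged, beta

- the list of constants is for 70 °C, to be carried to other temperatures by the activation energies and enthalpies

To whoever takes over the bench: these flasks differ in their bath. The 18 mol% of free catalyst works by turns. Each catalyst owes 5.56 turns on starting material and 11.1 on second substrate.

We count what a turn through catalyst intermediate B costs. Reagent sends it on with 0.045 M⁻¹ s⁻¹ times [reagent], and it falls to spent catalyst A with 5.4 × 10⁻⁶ s⁻¹. In delta, at 70 °C, that gives 250 passes per loss at the charged [reagent], a turnover number. But [reagent] sinks as the turns are made, so each pass grows riskier.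

Catalyst lost per second product made is the loss constant over the onward constant times [reagent]. The ratio of the constants is 0.120 mM. We sum while [reagent] falls from 30.0 mM to 10.0 mM, leaving aside what the target takes. The sum is that ratio times the logarithm of the fall, and it comes to 7.32% of the charged catalyst in delta. We call this share, lost to spent catalyst A while the second substrate is worked through, the toll.

Heat moves the toll. The loss step has 120 kJ mol⁻¹ and the onward step 65.0 kJ mol⁻¹. Binding of second substrate, with 74.0 kJ mol⁻¹, speeds up by a factor of 15 from delta's bath to alpha's. Over that span the ratio therefore grows by 7.48, and alpha's toll is 54.8%, about half of its catalyst. Beta's toll lies between them, since the loss step climbs faster with heat than the onward step.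

The target's turns then fall on the survivors: 12.3 each in alpha and 5.99 in delta, about twice as many. Heat speeds the turns too, and the binding constant of starting material is 2.78 M⁻¹ in alpha against 50 M⁻¹ in delta, so we put no figure on the target. We commit to delta as the best flask, and its load per survivor is lighter than alpha's.

The forecast names delta as best, with 26% for alpha, 50% for delta and 39% for beta, holding that “the coolest flask should win despite being incomplete”.

The simulation gives 26.4% in alpha, 46.0% in beta and 54.2% in delta, so delta is best. At 40.0 h, alpha holds 52.2% of its catalyst as spent catalyst A, against our toll of 54.8%. Delta left until 4.0 d still has 6.0% of its second substrate. Its toll of 7.32% stands there against a reading of 9.11% spent catalyst A.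

The constants used here are those of an exercise; the rest is arithmetic.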